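Plan
- Retrosynthesis: the two acetates and the angelate are cut last. The ring bond C1–C6 of the cyclohexane (angelate-bearing carbinol carbon to the neighbouring ring CH2) is then cut as a ketyl–enone coupling, followed by the isopropenyl–C4 bond (alkenyllithium plus lactone) and the C2–C3 bond (alkylation of an acyl oxazolidinone).
- Enabling feature: C1–O and C4–O are para on the ring and the methyl-bearing C5 lies between C4 and C6. With C4 as a ketone, C6 is the β-carbon of a 2-methyl enone and C1 an aldehyde carbon (γ-hydroxy ketone pattern).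
- Forward: (R)-citronellic acid supplies C1, C2 and the whole side chain (10 of 15 skeletal carbons); bromoacetate supplies C3–C4; an isopropenyl unit supplies C5, C6 and the ring methyl. The only ring closes in step 9.
- Stereochemistry: side-chain C2 from the chiral pool; ring C2 from the oxazolidinone auxiliary; side-chain C4 from Corey–Bakshi–Shibata reduction; ring C1 and C5 in the ring closure (C5 thermodynamic); ring C4 by equatorial hydride delivery.
- Oxygen differentiation: the ring closure frees only the C1 hydroxyl (angelate), C4 stays a ketone and the side-chain oxygen is silylated; both acetates go on together at the end.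

Key step: step 9

Remark: the target is read as the (Z)-2-methylbut-2-enoate (angelate) with (1R,2S,4R,5S) ring and (2R,4R) side-chain configuration; (R)-citronellic acid and the other inputs are taken as commercial.

Step 1
Reactants: 1 (R)-citronellic acid; 2 (4S)-4-benzyl-1,3-oxazolidin-2-one
Product: 4 (4S)-4-benzyl-3-[(3R)-3,7-dimethyloct-6-enoyl]-1,3-oxazolidin-2-one, via mixed pivalic anhydride 3 (not isolated)
Conditions: t-BuCOCl, Et3N, THF, –20 °C; then 2, LiCl, rt
Reagents that add atoms: pivaloyl chloride, CC(C)(C)C(Cl)=O (its acyl group stays only in intermediate 3)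
Why: N-acylation of the oxazolidinone through a mixed anhydride should give the imide without touching the remote methyl stereocentre, and no new stereocentre is formed.

Step 2
Reactants: 4 (4S)-4-benzyl-3-[(3R)-3,7-dimethyloct-6-enoyl]-1,3-oxazolidin-2-one
Product: 6 tert-butyl (3S,4R)-3-{[(4S)-4-benzyl-2-oxo-1,3-oxazolidin-3-yl]carbonyl}-4,8-dimethylnon-7-enoate, via sodium enolate 5 (not isolated)
Conditions: NaN(SiMe3)2, THF, –78 °C; then BrCH2CO2t-Bu, –78 to –40 °C
Reagents that add atoms: tert-butyl bromoacetate, BrCC(=O)OC(C)(C)C; sodium bis(trimethylsilyl)amide, C[Si](C)(C)[N-][Si](C)(C)C.[Na+] (sodium stays only in intermediate 5)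
Why: Evans alkylation, in which the benzyl group shields one face of the chelated Z-enolate so that the bromoacetate should enter from the other face and set the new centre as 3S (the future ring carbon that carries the side chain).

Step 3
Reactants: 6 tert-butyl (3S,4R)-3-{[(4S)-4-benzyl-2-oxo-1,3-oxazolidin-3-yl]carbonyl}-4,8-dimethylnon-7-enoate
Product: 8 (4S)-4-[(2R)-6-methylhept-5-en-2-yl]oxolan-2-one, via hydroxy tert-butyl ester 7 (not isolated)
Conditions: LiBH4, H2O (1 equiv), Et2O, 0 °C; then TsOH·H2O (cat.), toluene, 80 °C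
Reagents that add atoms: none
Why: Reductive cleavage of the imide should free the primary alcohol and release the auxiliary while the tert-butyl ester survives, and acid-catalysed lactonisation then stores the future aldehyde carbon as CH2–O and the future ketone carbon as the lactone carbonyl.

Step 4
Reactants: 8 (4S)-4-[(2R)-6-methylhept-5-en-2-yl]oxolan-2-one
Product: 9 (4S)-4-[(2R)-6-methyl-4-oxohept-5-en-2-yl]oxolan-2-one
Conditions: CrO3, 3,5-dimethylpyrazole, CH2Cl2, –20 °C
Reagents that add atoms: chromium trioxide, O=[Cr](=O)=O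
Why: Allylic oxidation by the CrO3–3,5-dimethylpyrazole complex should attack the only allylic CH2, and oxygenation at either end of the allylic system converges (directly or by 1,3-transposition of the tertiary chromate) on the conjugated β,β-dimethyl enone while the lactone is inert.

Step 5
Reactants: 9 (4S)-4-[(2R)-6-methyl-4-oxohept-5-en-2-yl]oxolan-2-one
Product: 10 (4S)-4-[(2R,4R)-4-hydroxy-6-methylhept-5-en-2-yl]oxolan-2-one
Conditions: (S)-Me-CBS oxazaborolidine ((3aS)-1-methyl-3,3-diphenyltetrahydro-3H-pyrrolo[1,2-c][1,3,2]oxazaborole, cat.), catecholborane, toluene, –78 °C; aqueous work-up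
Reagents that add atoms: none
Why: Corey–Bakshi–Shibata reduction, in which the alkenyl group acts as the large substituent so that the (S)-catalyst should deliver hydride to the face giving the (R)-allylic alcohol, with lactone and alkene untouched at –78 °C.

Step 6
Reactants: 10 (4S)-4-[(2R,4R)-4-hydroxy-6-methylhept-5-en-2-yl]oxolan-2-one
Product: 11 (4S)-4-[(2R,4R)-4-{[tert-butyl(dimethyl)silyl]oxy}-6-methylhept-5-en-2-yl]oxolan-2-one
Conditions: t-BuMe2SiCl, imidazole, DMF, rt
Reagents that add atoms: tert-butyl(chloro)dimethylsilane, CC(C)(C)[Si](C)(C)Cl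
Why: Standard silylation should protect the allylic alcohol against the organolithium and oxidation steps and keep it distinct from the ring carbinol formed later.

Step 7
Reactants: 11 (4S)-4-[(2R,4R)-4-{[tert-butyl(dimethyl)silyl]oxy}-6-methylhept-5-en-2-yl]oxolan-2-one
Product: 13 (5S,6R,8R)-8-{[tert-butyl(dimethyl)silyl]oxy}-5-(hydroxymethyl)-2,6,10-trimethylundeca-1,9-dien-3-one, via lithium lactolate 12 (not isolated)
Conditions: 2-bromopropene, t-BuLi (2 equiv), Et2O, –78 °C; then 11, THF, –78 °C; AcOH quench at –78 °C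
Reagents that add atoms: prop-1-en-2-yllithium, [Li]C(C)=C, made in the flask from 2-bromopropene, CC(Br)=C (lithium stays only in intermediate 12)
Why: Mono-addition of an alkenyllithium to a γ-lactone, where the tetrahedral lactolate is stable at –78 °C and collapses only on protonation, should unveil the 2-methyl enone and the primary alcohol in one operation.

Step 8
Reactants: 13 (5S,6R,8R)-8-{[tert-butyl(dimethyl)silyl]oxy}-5-(hydroxymethyl)-2,6,10-trimethylundeca-1,9-dien-3-one
Product: 14 (2S)-2-[(2R,4R)-4-{[tert-butyl(dimethyl)silyl]oxy}-6-methylhept-5-en-2-yl]-5-methyl-4-oxohex-5-enal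
Conditions: Dess–Martin periodinane, CH2Cl2, 0 °C to rt
Reagents that add atoms: none
Why: Dess–Martin oxidation under non-basic conditions should give the γ-keto aldehyde without epimerising the α-stereocentre or disturbing the enone and silyl ether.

Step 9
Reactants: 14 (2S)-2-[(2R,4R)-4-{[tert-butyl(dimethyl)silyl]oxy}-6-methylhept-5-en-2-yl]-5-methyl-4-oxohex-5-enal
Product: 15 (2S,4R,5S)-5-[(2R,4R)-4-{[tert-butyl(dimethyl)silyl]oxy}-6-methylhept-5-en-2-yl]-4-hydroxy-2-methylcyclohexan-1-one
Conditions: SmI2 (0.1 M in THF, 2.2 equiv), t-BuOH (2 equiv), THF, –78 °C, high dilution; then DBU (cat.), CH2Cl2, rt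
Reagents that add atoms: none
Why: Electron transfer from SmI2 to the aldehyde gives a samarium ketyl whose carbon adds to the unsubstituted β-carbon of the 2-methyl enone, and the resulting α-keto radical is reduced by a second SmI2 to a trivalent samarium enolate that t-BuOH protonates. The closest known reaction type is the SmI2-mediated ketyl–olefin reductive cyclisation onto α,β-unsaturated carbonyl acceptors. The six-membered ring closes in the 6-endo-trig mode, since the attacked CH2 is the terminus of the alkene and both alkene carbons end up in the ring. The carbinol centre C4 should be set in a chair-like transition state with the large C5 side chain and the solvated O–Sm group both equatorial (trans), and the C2 methyl centre is set by enolate protonation and settles equatorial under the base equilibration because it is α to the ketone. The step needs chemoselectivity for the enone over the trisubstituted side-chain alkene and 6-endo over 5-exo regioselectivity; the first is secured by the polarity match of the nucleophilic ketyl with the electron-poor alkene (isolated alkene and allylic silyl ether are inert to SmI2), the second by the disubstituted, electronically mismatched α-carbon. The product carries the two ring oxygens differentiated as free alcohol and ketone.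

Step 10
Reactants: 15 (2S,4R,5S)-5-[(2R,4R)-4-{[tert-butyl(dimethyl)silyl]oxy}-6-methylhept-5-en-2-yl]-4-hydroxy-2-methylcyclohexan-1-one
Product: 16 (1R,2S,5S)-2-[(2R,4R)-4-{[tert-butyl(dimethyl)silyl]oxy}-6-methylhept-5-en-2-yl]-5-methyl-4-oxocyclohexyl (2Z)-2-methylbut-2-enoate
Conditions: angelic acid, 2,4,6-trichlorobenzoyl chloride, Et3N, toluene, rt; then 15, 80 °C (no 4-(dimethylamino)pyridine)
Reagents that add atoms: angelic acid, C/C=C(/C)C(=O)O
Why: Yamaguchi-type esterification through the mixed trichlorobenzoic anhydride without a nucleophilic catalyst is the known way to form angelates without Z-to-E isomerisation, and only one hydroxyl is free.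

Step 11
Reactants: 16 (1R,2S,5S)-2-[(2R,4R)-4-{[tert-butyl(dimethyl)silyl]oxy}-6-methylhept-5-en-2-yl]-5-methyl-4-oxocyclohexyl (2Z)-2-methylbut-2-enoate
Product: 17 (1R,2S,4R,5S)-2-[(2R,4R)-4-{[tert-butyl(dimethyl)silyl]oxy}-6-methylhept-5-en-2-yl]-4-hydroxy-5-methylcyclohexyl (2Z)-2-methylbut-2-enoate
Conditions: LiBH(s-Bu)3 (1.1 equiv), THF, –78 °C; H2O quench
Reagents that add atoms: none
Why: Bulky-hydride reduction of a 2-methylcyclohexanone proceeds by equatorial attack and should give the axial alcohol cis to the methyl group (4R), while the hindered β-substituted enoate and the silyl ether should survive at –78 °C.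

Step 12
Reactants: 17 (1R,2S,4R,5S)-2-[(2R,4R)-4-{[tert-butyl(dimethyl)silyl]oxy}-6-methylhept-5-en-2-yl]-4-hydroxy-5-methylcyclohexyl (2Z)-2-methylbut-2-enoate
Product: 18 (1R,2S,4R,5S)-4-hydroxy-2-[(2R,4R)-4-hydroxy-6-methylhept-5-en-2-yl]-5-methylcyclohexyl (2Z)-2-methylbut-2-enoate
Conditions: Bu4NF, AcOH, THF, 0 °C to rt
Reagents that add atoms: none
Why: Buffered fluoride desilylation should free the allylic alcohol without acyl migration, since the angelate is 1,4 to the ring hydroxyl and remote from the side-chain hydroxyl.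

Step 13
Reactants: 18 (1R,2S,4R,5S)-4-hydroxy-2-[(2R,4R)-4-hydroxy-6-methylhept-5-en-2-yl]-5-methylcyclohexyl (2Z)-2-methylbut-2-enoate
Product: 19 (1R,2S,4R,5S)-4-acetoxy-2-[(2R,4R)-4-acetoxy-6-methylhept-5-en-2-yl]-5-methylcyclohexyl (2Z)-2-methylbut-2-enoate
Conditions: Ac2O, pyridine, 4-(dimethylamino)pyridine (cat.), CH2Cl2, rt
Reagents that add atoms: acetic anhydride, CC(=O)OC(C)=O
Why: Nucleophile-catalysed acetylation should esterify both secondary alcohols (the axial ring alcohol needs the catalyst) with retention, and a preformed angelate is stable to these conditions.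

Compound list
1 | (R)-citronellic acid, (3R)-3,7-dimethyloct-6-enoic acid | C[C@H](CCC=C(C)C)CC(=O)O | starting material
2 | (4S)-4-benzyl-1,3-oxazolidin-2-one | O=C1N[C@@H](Cc2ccccc2)CO1 | starting material
3 | (3R)-3,7-dimethyloct-6-enoic pivalic anhydride | C[C@H](CCC=C(C)C)CC(=O)OC(=O)C(C)(C)C | intermediate
4 | (4S)-4-benzyl-3-[(3R)-3,7-dimethyloct-6-enoyl]-1,3-oxazolidin-2-one | C[C@H](CCC=C(C)C)CC(=O)N1[C@@H](Cc2ccccc2)COC1=O | intermediate
5 | sodium (Z)-enolate of 4 | C[C@H](CCC=C(C)C)/C=C(\[O-])N1[C@@H](Cc2ccccc2)COC1=O.[Na+] | intermediate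
6 | tert-butyl (3S,4R)-3-{[(4S)-4-benzyl-2-oxo-1,3-oxazolidin-3-yl]carbonyl}-4,8-dimethylnon-7-enoate | CC(C)(C)OC(=O)C[C@@H]([C@H](C)CCC=C(C)C)C(=O)N1[C@@H](Cc2ccccc2)COC1=O | intermediate
7 | tert-butyl (3S,4R)-3-(hydroxymethyl)-4,8-dimethylnon-7-enoate | CC(C)(C)OC(=O)C[C@@H]([C@H](C)CCC=C(C)C)CO | intermediate
8 | (4S)-4-[(2R)-6-methylhept-5-en-2-yl]oxolan-2-one | O=C1C[C@@H]([C@H](C)CCC=C(C)C)CO1 | intermediate
9 | (4S)-4-[(2R)-6-methyl-4-oxohept-5-en-2-yl]oxolan-2-one | O=C1C[C@@H]([C@H](C)CC(=O)C=C(C)C)CO1 | intermediate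
10 | (4S)-4-[(2R,4R)-4-hydroxy-6-methylhept-5-en-2-yl]oxolan-2-one | O=C1C[C@@H]([C@H](C)C[C@@H](O)C=C(C)C)CO1 | intermediate
11 | (4S)-4-[(2R,4R)-4-{[tert-butyl(dimethyl)silyl]oxy}-6-methylhept-5-en-2-yl]oxolan-2-one | O=C1C[C@@H]([C@H](C)C[C@@H](O[Si](C)(C)C(C)(C)C)C=C(C)C)CO1 | intermediate
12 | lithium 2-(prop-1-en-2-yl)oxolan-2-olate derived from 11 (lactolate, mixture at the ketal carbon) | [Li+].[O-]C1(C(C)=C)C[C@@H]([C@H](C)C[C@@H](O[Si](C)(C)C(C)(C)C)C=C(C)C)CO1 | intermediate
13 | (5S,6R,8R)-8-{[tert-butyl(dimethyl)silyl]oxy}-5-(hydroxymethyl)-2,6,10-trimethylundeca-1,9-dien-3-one | C=C(C)C(=O)C[C@@H]([C@H](C)C[C@@H](O[Si](C)(C)C(C)(C)C)C=C(C)C)CO | intermediate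
14 | (2S)-2-[(2R,4R)-4-{[tert-butyl(dimethyl)silyl]oxy}-6-methylhept-5-en-2-yl]-5-methyl-4-oxohex-5-enal | C=C(C)C(=O)C[C@@H]([C@H](C)C[C@@H](O[Si](C)(C)C(C)(C)C)C=C(C)C)C=O | intermediate
15 | (2S,4R,5S)-5-[(2R,4R)-4-{[tert-butyl(dimethyl)silyl]oxy}-6-methylhept-5-en-2-yl]-4-hydroxy-2-methylcyclohexan-1-one | O[C@@H]1C[C@H](C)C(=O)C[C@H]1[C@H](C)C[C@@H](O[Si](C)(C)C(C)(C)C)C=C(C)C | intermediate
16 | (1R,2S,5S)-2-[(2R,4R)-4-{[tert-butyl(dimethyl)silyl]oxy}-6-methylhept-5-en-2-yl]-5-methyl-4-oxocyclohexyl (2Z)-2-methylbut-2-enoate | C/C=C(/C)C(=O)O[C@@H]1C[C@H](C)C(=O)C[C@H]1[C@H](C)C[C@@H](O[Si](C)(C)C(C)(C)C)C=C(C)C | intermediate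
17 | (1R,2S,4R,5S)-2-[(2R,4R)-4-{[tert-butyl(dimethyl)silyl]oxy}-6-methylhept-5-en-2-yl]-4-hydroxy-5-methylcyclohexyl (2Z)-2-methylbut-2-enoate | C/C=C(/C)C(=O)O[C@@H]1C[C@H](C)[C@H](O)C[C@H]1[C@H](C)C[C@@H](O[Si](C)(C)C(C)(C)C)C=C(C)C | intermediate
18 | (1R,2S,4R,5S)-4-hydroxy-2-[(2R,4R)-4-hydroxy-6-methylhept-5-en-2-yl]-5-methylcyclohexyl (2Z)-2-methylbut-2-enoate | C/C=C(/C)C(=O)O[C@@H]1C[C@H](C)[C@H](O)C[C@H]1[C@H](C)C[C@@H](O)C=C(C)C | intermediate
19 | (1R,2S,4R,5S)-4-acetoxy-2-[(2R,4R)-4-acetoxy-6-methylhept-5-en-2-yl]-5-methylcyclohexyl (2Z)-2-methylbut-2-enoate | C/C=C(/C)C(=O)O[C@@H]1C[C@H](C)[C@H](OC(C)=O)C[C@H]1[C@H](C)C[C@H](C=C(C)C)OC(C)=O | target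

Total step count: 13. Longest linear sequence: 13 steps (fully linear from 1).

Steps most likely to fail

Step 9. The ketyl may add with poor facial selectivity at the carbinol carbon, and two-electron reduction of the enone may compete with ring closure. If the cyclisation of 14 delivers mainly the epimeric axial alcohol, (2S,4S,5S)-5-[(2R,4R)-4-{[tert-butyl(dimethyl)silyl]oxy}-6-methylhept-5-en-2-yl]-4-hydroxy-2-methylcyclohexan-1-one F3, this material is not discarded. It is esterified with angelic acid under Mitsunobu conditions (PPh3, diisopropyl azodicarboxylate, toluene, 0 °C), which inverts the carbinol centre and installs the ester in one operation. The fallback sets out from 14 and rejoins the route at 16.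

Step 4. Hydrogen abstraction from the allylic methyl groups and over-oxidation may erode the chromium-mediated oxidation. The fallback sets out from 8 with a Schenck ene reaction (O2, tetraphenylporphyrin, visible light, CH2Cl2, 0 °C). This should give the tertiary allylic hydroperoxide (4S)-4-[(2R,4E)-6-hydroperoxy-6-methylhept-4-en-2-yl]oxolan-2-one F1, which is reduced in the same flask with PPh3 to (4S)-4-[(2R,4E)-6-hydroxy-6-methylhept-4-en-2-yl]oxolan-2-one F2 and separated from its regioisomer. Babler–Dauben oxidative transposition with pyridinium chlorochromate, C5H5NH[CrO3Cl], in CH2Cl2 then gives the enone, rejoining the route at 9.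

Step 10. Isomerisation of the Z-enoate to the E-isomer during acyl transfer, and slow acylation of the hindered alcohol, may spoil the esterification. The fallback sets out from 15 and builds the double bond after the ester bond. Esterification with 2-[bis(2,2,2-trifluoroethoxy)phosphoryl]propanoic acid (dicyclohexylcarbodiimide, 4-(dimethylamino)pyridine, CH2Cl2) gives (1R,2S,5S)-2-[(2R,4R)-4-{[tert-butyl(dimethyl)silyl]oxy}-6-methylhept-5-en-2-yl]-5-methyl-4-oxocyclohexyl 2-[bis(2,2,2-trifluoroethoxy)phosphoryl]propanoate F4. Still–Gennari olefination (KN(SiMe3)2, 18-crown-6, acetaldehyde, THF, –78 °C) should then give the Z-enoate, rejoining the route at 16.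

Further compounds
F1 | step 4 | (4S)-4-[(2R,4E)-6-hydroperoxy-6-methylhept-4-en-2-yl]oxolan-2-one | O=C1C[C@@H]([C@H](C)C/C=C/C(C)(C)OO)CO1
F2 | step 4 | (4S)-4-[(2R,4E)-6-hydroxy-6-methylhept-4-en-2-yl]oxolan-2-one | O=C1C[C@@H]([C@H](C)C/C=C/C(C)(C)O)CO1
F3 | step 9 | (2S,4S,5S)-5-[(2R,4R)-4-{[tert-butyl(dimethyl)silyl]oxy}-6-methylhept-5-en-2-yl]-4-hydroxy-2-methylcyclohexan-1-one | O[C@H]1C[C@H](C)C(=O)C[C@H]1[C@H](C)C[C@@H](O[Si](C)(C)C(C)(C)C)C=C(C)C
F4 | step 10 | (1R,2S,5S)-2-[(2R,4R)-4-{[tert-butyl(dimethyl)silyl]oxy}-6-methylhept-5-en-2-yl]-5-methyl-4-oxocyclohexyl 2-[bis(2,2,2-trifluoroethoxy)phosphoryl]propanoate | CC(C(=O)O[C@@H]1C[C@H](C)C(=O)C[C@H]1[C@H](C)C[C@@H](O[Si](C)(C)C(C)(C)C)C=C(C)C)P(=O)(OCC(F)(F)F)OCC(F)(F)F
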